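Right-handed substrate barely moves: the zeta run still reads 48.0 % of the charge at 12.0 d. The excess hangs on one ratio, c(left-handed substrate)/c(right-handed substrate), which equals one minus the excess over one plus the excess. For 80 % it must fall to 11.1 %, the allowed ratio.

| flask | left-handed substrate | right-handed substrate | solid reagent | catalyst | remark | time |
|---|---|---|---|---|---|---|
| zeta | 48 mM | 48 mM | 3 equiv | 0.24 mol% | run made earlier |  |
| eta | 48 mM | 48 mM | 3 equiv | 0.54 mol% | run made earlier |  |
| alpha | 72 mM | 72 mM | 3 equiv | 0.36 mol% | run made earlier |  |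
| flask | 48 mM | 48 mM | 3.00 equiv | 0.36 mol% |  | 10 d |

| run | time / d | right-handed substrate / % | left-handed substrate / % | left-handed product / % |
|---|---|---|---|---|
| zeta | 0.625 | 49.7 | 41.1 | 9.3 |
| zeta | 1.67 | 49.3 | 29.6 | 21.2 |
| zeta | 3.00 | 50.5 | 19.0 | 30.0 |
| zeta | 5.00 | 49.5 | 11.4 | 39.0 |
| zeta | 8.00 | 46.9 | 9.2 | 41.4 |
| zeta | 10.0 | 49.1 | 6.9 | 44.2 |
| zeta | 12.0 | 48.0 | 7.3 | 44.4 |
| eta | 1.04 | 51.1 | 25.6 | 25.6 |
| eta | 1.67 | 47.7 | 15.3 | 32.6 |
| eta | 2.00 | 49.6 | 13.1 | 37.0 |
| eta | 3.00 | 47.2 | 6.5 | 42.8 |
| eta | 5.00 | 47.6 | 1.7 | 47.2 |
| eta | 8.00 | 47.4 | 1.2 | 48.6 |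
| eta | 12.0 | 44.1 | 0 | 48.2 |
| alpha | 1.04 | 48.6 | 27.9 | 21.7 |
| alpha | 1.67 | 49.7 | 18.5 | 30.7 |
| alpha | 3.00 | 50.0 | 6.2 | 41.6 |
| alpha | 6.00 | 49.5 | 1.2 | 46.1 |
| alpha | 12.0 | 45.4 | 1.3 | 49.6 |

(each reading ± 1 percentage point)

- catalyst is single-handed; left-handed substrate and right-handed substrate are mirror images of each other, charged as a racemate, each of them at the stated concentration
- solid, in amounts per volume of the solution: solid reagent
- what was read earlier has a scatter of 1 percentage point, one standard deviation
- at the start none of the solid reagent is in solution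

1. whether the excess of right-handed substrate over left-handed substrate among what is left of the two reaches 80 % by 10 d (no / yes)
2. the highest excess of right-handed substrate over left-handed substrate among what is left of the two up to 10 d

Our own reckoning treats left-handed substrate as pseudo-first-order. The zeta reading at 3.00 d gives 0.323 /d, and scaling by loading gives 0.484 /d for the flask. The flask's ratio then reaches the allowed value after 4.54 d, earlier than 5.00 d, the zeta reading after which the left-handed readings fall more slowly. So we say yes, and this reckoning gives a time, not a top.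

The forecast says yes, with a top of 94 %, and its grounds for a full finish include that “late right-handed loss in eta and alpha hints the catalyst is still alive”.

The flask gives yes, with a top of 89.7 %.

    partner + catalyst + left-handed substrate → catalyst + left-handed product (k = 11300 /M²/h)
    partner + catalyst + right-handed substrate → catalyst + right-handed product (k = 162 /M²/h)
    2 partner → self-condensation product (k = 0.506 /M/h)
    catalyst ⇌ dormant form (K = 9.40, k = 0.0116 /h)
    solid reagent ⇌ partner, rate k5*(cs5 - [partner]) while solid is left; crystals form when [partner] > cs5 (solubility = 23.0 mM, k = 0.134 /h)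

The flask meets the allowed ratio at 5.67 d, later than our 4.54 d, with right-handed substrate at 48.4 % and so left-handed substrate at 5.37 % of the charge. Our reckoned left-handed half-life of 1.43 d compares with 7.2 d by the step making left-handed product at 10.0 d, when the flask holds catalyst at 13.8 % and dormant form at 86.2 % of the catalyst charged. The yes would turn to no if the flask behaved like the zeta run at 0.24 mol%, whose last ratio reads 15.2 %, above the allowed ratio.

(The data are calculated on assumed constants; noise was put on by code.)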